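**Retrosynthetic overview**
- Feature: in ring B (C5–C10) the adjacent atoms C8 and C9 each carry one carbon (C17, C11) beside the methyl-bearing quaternary C10. This is the imprint of a maleic dienophile on a C10=C5–C6=C7 diene held in ring A.
- Last bonds: C12–C13 by hydroboration of a C9 vinyl group and B-alkyl Suzuki coupling with 3-bromofuran-2(5H)-one; C11=C12 by methylenation of a C11 lactol; the C17 alcohol from the less hindered ester.
- C4(CH2OH)2 comes from a C4 ketone by methoxymethylenation, formaldehyde aldol and reduction. The ketone comes from the C4 carbinol that steered the cycloaddition.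
- Key disconnection C9–C10 and C7–C8: endo Diels–Alder of an (R)-C4-silyloxy 2-methyl-1-vinylcyclohexene with maleic anhydride, anti to the silyloxy group. C5=C6 is then hydrogenated anti to the methyl group, and only afterwards is C9 equilibrated, in the locked trans-decalin.
- Ring order: ring A (bought as 3-methylcyclohex-2-enone), then ring B (Diels–Alder), then the butenolide (bought, attached last).

Key step: step 5

Remark: labdane numbering is used (ring A = C1–C5, C10; ring B = C5–C10; C20 = methyl on C10; C17 on C8; C11, C12 and the butenolide C13–C16 on C9; C18/C19 on C4). "α" means the face of the C10 methyl group and "β" the opposite face. The target is then 10-Me α, H5 β, C17 β, C11 α, i.e. (5S,8S,9R,10S); C4 of the target is not stereogenic.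

Step 1
Reactants: 1 3-methylcyclohex-2-en-1-one
Product: 2 2-iodo-3-methylcyclohex-2-en-1-one
Conditions: I2, K2CO3, DMAP (cat.), THF/H2O, rt
Reagents that add atoms: iodine, II
Why: Amine-mediated α-iodination of an enone (Baylis–Hillman-type conjugate addition of DMAP, iodination of the enolate, elimination) should give the α-iodoenone.

Step 2
Reactants: 2 2-iodo-3-methylcyclohex-2-en-1-one
Product: 3 (R)-2-iodo-3-methylcyclohex-2-en-1-ol
Conditions: (S)-1-methyl-3,3-diphenyltetrahydro-1H,3H-pyrrolo[1,2-c][1,3,2]oxazaborole (10 mol %), BH3·SMe2, THF, −20 °C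
Reagents that add atoms: none
Why: Corey–Bakshi–Shibata reduction in which the α-iodoalkenyl arm acts as the large group, so the (S)-catalyst should give the (R)-carbinol, the future C4 control element.

Step 3
Reactants: 3 (R)-2-iodo-3-methylcyclohex-2-en-1-ol
Product: 4 (R)-TBS ether of the iodo alcohol
Conditions: TBSCl, imidazole, DMF, rt
Reagents that add atoms: tert-butyldimethylsilyl chloride, CC(C)(C)[Si](C)(C)Cl
Why: Imidazole-promoted silylation of a secondary allylic alcohol, which leaves the stereocentre untouched.

Step 4
Reactants: 4 (R)-TBS ether of the iodo alcohol; 5 tributyl(vinyl)stannane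
Product: 6 (R)-tert-butyl[(2-ethenyl-3-methylcyclohex-2-en-1-yl)oxy]dimethylsilane
Conditions: Pd2(dba)3 (cat.), AsPh3, CuI, NMP, 50 °C
Reagents that add atoms: none
Why: Stille coupling of a vinyl iodide with a vinylstannane, with the arsine ligand and copper co-catalyst suited to a hindered tetrasubstituted iodide, should give the diene with the silyl ether intact.

Step 5
Reactants: 6 (R)-tert-butyl[(2-ethenyl-3-methylcyclohex-2-en-1-yl)oxy]dimethylsilane; 7 maleic anhydride
Product: 8 endo anhydride adduct (Δ5-octalin; 10-Me α; 4-OTBS α; C8 and C9 carbonyls β)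
Conditions: PhMe, BHT (cat.), 90 °C, sealed tube
Reagents that add atoms: none
Why: A concerted suprafacial [4+2] cycloaddition, the thermal Diels–Alder reaction long used for 2-methyl-1-vinylcyclohexenes with maleic-type dienophiles, forms C9–C10 and C7–C8 and closes ring B by intermolecular annulation onto the C10=C5–C6=C7 diene, leaving C5=C6. A(1,2) strain with the vinyl group holds the C4 silyloxy group pseudoaxial, so the dienophile should add to the opposite diene face; this fixes C10 with its methyl group cis to OTBS on ring A (both α). Endo addition (Alder rule, anhydride carbonyls under C5–C6) places C11 and C17 on the β face, trans to the "inside" methyl group, so C8 has its final configuration and C9 is epimeric, to be corrected in step 8. The step needs face selectivity, secured by the bulky pseudoaxial OTBS, and endo selectivity, secured by the cyclic cis-dienophile; regiochemistry does not arise with a symmetric dienophile. A strong dienophile is chosen because bond formation at the tetrasubstituted terminus C10, which creates the quaternary centre, is the slow event.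

Step 6
Reactants: 8 endo anhydride adduct
Product: 10 cis-dimethyl diester of the Δ5-octalin, via half-ester 9 (not isolated)
Conditions: MeOH, DMAP (cat.), CH2Cl2, rt; then TMSCHN2, PhMe/MeOH, 0 °C
Reagents that add atoms: methanol, CO; (trimethylsilyl)diazomethane, C[Si](C)(C)C=[N+]=[N-]
Why: Alcoholysis of a cyclic anhydride (faster at the less hindered C17 carbonyl, though either half-ester serves) and O-methylation of the acid under non-acidic conditions that spare the allylic silyl ether.

Step 7
Reactants: 10 cis-dimethyl diester of the Δ5-octalin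
Product: 11 cis-diester of the trans-decalin (H5 β)
Conditions: H2 (1 atm), [Ir(cod)(PCy3)(py)]PF6 (cat.), CH2Cl2, rt
Reagents that add atoms: none
Why: Homogeneous iridium-catalysed hydrogenation of a hindered trisubstituted alkene; the α face is blocked by the axial C10 methyl and the axial C4 silyloxy group while the β-oriented ester carbonyls can bind the metal, so hydrogen should add from the β face and set H5 β (trans ring fusion).

Step 8
Reactants: 11 cis-diester of the trans-decalin
Product: 12 trans-diequatorial diester (C17 β; C11 α)
Conditions: NaOMe, MeOH, reflux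
Reagents that add atoms: none
Why: Base-mediated ester epimerisation under thermodynamic control: in the rigid trans-decalin the only arrangement with both esters equatorial is C17 β/C11 α, so reversible enolisation at C9 (and C8) should drain the axial C11 ester into 12.

Step 9
Reactants: 12 trans-diequatorial diester
Product: 13 4α-alcohol diester
Conditions: 48% aq. HF, MeCN, rt
Reagents that add atoms: none
Why: Fluoride-mediated desilylation of a hindered secondary TBS ether, to which methyl esters are inert.

Step 10
Reactants: 13 4α-alcohol diester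
Product: 14 4-ketone diester
Conditions: Dess–Martin periodinane, CH2Cl2, rt
Reagents that add atoms: none
Why: Dess–Martin oxidation under neutral conditions; the trans ring fusion at C5, now α to the ketone, is expected to be the more stable one (as in trans-fused 4-oxo steroids) and should hold.

Step 11
Reactants: 14 4-ketone diester
Product: 16 C4 carbaldehyde diester, via enol ether 15 (not isolated)
Conditions: Ph3P(CH2OMe)Cl, KN(SiMe3)2, THF, 0 °C to rt; then 2 M HCl, THF, rt
Reagents that add atoms: (methoxymethyl)triphenylphosphonium chloride, COC[P+](c1ccccc1)(c1ccccc1)c1ccccc1.[Cl-]; water, O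
Why: Wittig methoxymethylenation and acid hydrolysis of the enol ether, the standard one-carbon homologation of a ketone to an aldehyde; the ketone should react far faster than the two hindered secondary esters, and the C4 configuration of 16 is of no consequence.

Step 12
Reactants: 16 C4 carbaldehyde diester
Product: 18 4,4-bis(hydroxymethyl) diester, via aldol 17 (not isolated)
Conditions: 37% aq. CH2O, K2CO3 (cat.), MeOH, 40 °C; then NaBH4, 0 °C
Reagents that add atoms: formaldehyde, C=O
Why: Tollens-type hydroxymethylation (crossed aldol of the α-branched aldehyde with formaldehyde, which cannot dehydrate) with borohydride reduction in place of the Cannizzaro step so that the methyl esters survive; both C4 substituents become CH2OH and C4 ceases to be a stereocentre.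

Step 13
Reactants: 18 4,4-bis(hydroxymethyl) diester
Product: 19 acetonide diester
Conditions: Me2C(OMe)2, PPTS (cat.), acetone, rt
Reagents that add atoms: 2,2-dimethoxypropane, COC(C)(C)OC
Why: Acid-catalysed transacetalisation should give the six-membered acetonide of the 1,3-diol.

Step 14
Reactants: 19 acetonide diester
Product: 20 C17 acid C11 methyl ester
Conditions: LiOH·H2O, THF/MeOH/H2O, rt; then 1 M HCl to pH 4, 0 °C
Reagents that add atoms: lithium hydroxide, [Li+].[OH-]
Why: Selective saponification: the C17 ester on C8 should hydrolyse much faster than the C11 ester shielded by the quaternary C10, and the carboxylate formed slows the second hydrolysis further.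

Step 15
Reactants: 20 C17 acid C11 methyl ester
Product: 21 C17 alcohol C11 methyl ester
Conditions: BH3·SMe2, THF, 0 °C to rt; aqueous work-up
Reagents that add atoms: none
Why: Chemoselective borane reduction of a carboxylic acid (through the acyloxyborane) in the presence of an ester and an acetonide.

Step 16
Reactants: 21 C17 alcohol C11 methyl ester
Product: 22 trans-fused C11 lactol
Conditions: i-Bu2AlH, CH2Cl2, −78 °C; aq. potassium sodium tartrate
Reagents that add atoms: none
Why: Partial reduction of an ester with i-Bu2AlH at low temperature; the aldehyde oxidation level is trapped as the lactol by the neighbouring C17 oxygen, which guards against over-reduction (any lactone formed from 21 gives the same lactol).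

Step 17
Reactants: 22 trans-fused C11 lactol
Product: 23 C9-vinyl C17 alcohol
Conditions: Ph3PCH3Br, KOtBu, THF, 0 °C to rt
Reagents that add atoms: methyltriphenylphosphonium bromide, C[P+](c1ccccc1)(c1ccccc1)c1ccccc1.[Br-]
Why: Wittig methylenation of a lactol through its open hydroxy aldehyde; the C9 aldehyde is already equatorial, the preferred position, so no epimerisation is expected.

Step 18
Reactants: 23 C9-vinyl C17 alcohol; 24 3-bromofuran-2(5H)-one
Product: 26 butenolide acetonide, via alkylborane 25 (not isolated)
Conditions: 9-BBN dimer, THF, rt; then 24, PdCl2(dppf) (cat.), AsPh3, aq. K3PO4, DMF, rt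
Reagents that add atoms: none
Why: Anti-Markovnikov hydroboration of the terminal alkene and B-alkyl Suzuki–Miyaura coupling with an α-bromo enoate-type vinyl bromide (as established for α-halo enones) should form C12–C13; phosphate base at room temperature is chosen to spare the butenolide, and excess borane tolerates the free hydroxyl.

Step 19
Reactants: 26 butenolide acetonide
Product: 27 target CNP0271381.1
Conditions: 1 M HCl, THF, rt
Reagents that add atoms: none
Why: Mild aqueous acid hydrolysis of the acetonide, to which the butenolide and the primary alcohols are stable.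

**Compound list**
1 | 3-methylcyclohex-2-en-1-one | CC1=CC(=O)CCC1 | starting material
2 | 2-iodo-3-methylcyclohex-2-en-1-one | CC1=C(I)C(=O)CCC1 | intermediate
3 | (R)-2-iodo-3-methylcyclohex-2-en-1-ol | CC1=C(I)[C@H](O)CCC1 | intermediate
4 | (R)-tert-butyl[(2-iodo-3-methylcyclohex-2-en-1-yl)oxy]dimethylsilane | CC1=C(I)[C@H](O[Si](C)(C)C(C)(C)C)CCC1 | intermediate
5 | tributyl(vinyl)stannane | CCCC[Sn](CCCC)(CCCC)C=C | starting material
6 | (R)-tert-butyl[(2-ethenyl-3-methylcyclohex-2-en-1-yl)oxy]dimethylsilane (diene; carbinol carbon = future C4) | CC1=C(C=C)[C@H](O[Si](C)(C)C(C)(C)C)CCC1 | intermediate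
7 | maleic anhydride | O=C1OC(=O)C=C1 | starting material
8 | endo Diels–Alder adduct: Δ5-octalin-8,9-dicarboxylic anhydride, 10-Me α, 4-OTBS α, C11 and C17 carbonyls β | C[C@@]12CCC[C@@H](O[Si](C)(C)C(C)(C)C)C1=CC[C@H](C(=O)OC3=O)[C@@H]23 | intermediate
9 | half-ester (C17 methyl ester, C11 acid; not isolated) | C[C@@]12CCC[C@@H](O[Si](C)(C)C(C)(C)C)C1=CC[C@H](C(=O)OC)[C@@H]2C(O)=O | intermediate
10 | cis-dimethyl diester of the Δ5-octalin (C11 β, C17 β, 4-OTBS α) | C[C@@]12CCC[C@@H](O[Si](C)(C)C(C)(C)C)C1=CC[C@H](C(=O)OC)[C@@H]2C(=O)OC | intermediate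
11 | cis-diester of the trans-decalin (H5 β; C11 ester β axial, C17 ester β equatorial) | C[C@@]12CCC[C@@H](O[Si](C)(C)C(C)(C)C)[C@H]1CC[C@H](C(=O)OC)[C@@H]2C(=O)OC | intermediate
12 | trans-diequatorial diester (C11 ester α, C17 ester β, 4-OTBS α) | C[C@@]12CCC[C@@H](O[Si](C)(C)C(C)(C)C)[C@H]1CC[C@H](C(=O)OC)[C@H]2C(=O)OC | intermediate
13 | 4α-alcohol diester | C[C@@]12CCC[C@@H](O)[C@H]1CC[C@H](C(=O)OC)[C@H]2C(=O)OC | intermediate
14 | 4-ketone diester (trans-fused) | C[C@@]12CCCC(=O)[C@H]1CC[C@H](C(=O)OC)[C@H]2C(=O)OC | intermediate
15 | C4 methoxymethylidene enol ether (E/Z mixture; not isolated) | C[C@@]12CCCC(=COC)[C@H]1CC[C@H](C(=O)OC)[C@H]2C(=O)OC | intermediate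
16 | C4 carbaldehyde diester (drawn as the equatorial 4β-CHO epimer; either epimer serves) | C[C@@]12CCC[C@H](C=O)[C@H]1CC[C@H](C(=O)OC)[C@H]2C(=O)OC | intermediate
17 | aldol: 4-formyl-4-(hydroxymethyl) diester (drawn with CH2OH β; not isolated) | C[C@@]12CCC[C@@](CO)(C=O)[C@H]1CC[C@H](C(=O)OC)[C@H]2C(=O)OC | intermediate
18 | 4,4-bis(hydroxymethyl) diester | C[C@@]12CCCC(CO)(CO)[C@H]1CC[C@H](C(=O)OC)[C@H]2C(=O)OC | intermediate
19 | acetonide (spiro-1,3-dioxane at C4) diester | C[C@@]12CCCC3(COC(C)(C)OC3)[C@H]1CC[C@H](C(=O)OC)[C@H]2C(=O)OC | intermediate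
20 | acetonide, C17 carboxylic acid, C11 methyl ester | C[C@@]12CCCC3(COC(C)(C)OC3)[C@H]1CC[C@H](C(O)=O)[C@H]2C(=O)OC | intermediate
21 | acetonide, C17 primary alcohol, C11 methyl ester | C[C@@]12CCCC3(COC(C)(C)OC3)[C@H]1CC[C@H](CO)[C@H]2C(=O)OC | intermediate
22 | acetonide, trans-fused lactol (C11 hemiacetal carbon bridged through O to C17; anomer mixture) | C[C@@]12CCCC3(COC(C)(C)OC3)[C@H]1CC[C@H](CO4)[C@H]2C4O | intermediate
23 | acetonide, C9 vinyl (α), C17 alcohol (β) | C[C@@]12CCCC3(COC(C)(C)OC3)[C@H]1CC[C@H](CO)[C@H]2C=C | intermediate
24 | 3-bromofuran-2(5H)-one | O=C1OCC=C1Br | starting material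
25 | B-(C12-alkyl)-9-borabicyclo[3.3.1]nonane (not isolated) | C[C@@]12CCCC3(COC(C)(C)OC3)[C@H]1CC[C@H](CO)[C@H]2CCB4C5CCCC4CCC5 | intermediate
26 | acetonide of the target (α-alkyl butenolide, C17 alcohol) | C[C@@]12CCCC3(COC(C)(C)OC3)[C@H]1CC[C@H](CO)[C@H]2CCC4=CCOC4=O | intermediate
27 | CNP0271381.1, (5S,8S,9R,10S)-triol butenolide | C[C@@]12CCCC(CO)(CO)[C@H]1CC[C@H](CO)[C@H]2CCC1=CCOC1=O | target

**Step count**
Total: 19 steps. Longest linear sequence: 19 steps (1 to 27); compounds 5, 7 and 24 are bought.

**Steps most likely to fail**

Step 5. The cycloaddition may be slow at the tetrasubstituted C10 terminus, because the methyl group sits inside the s-cis diene. The forcing conditions then needed would bring polymerisation, [1,5]-hydrogen shift of the diene or erosion of endo selectivity. The fallback sets out from 6 and uses dimethyl acetylenedicarboxylate (neat or in toluene, 110 °C), the dienophile with the longest record for such dienes and one that raises no endo/exo question. It should give the 5,8-diene diester F1, with C10 again set anti to OTBS. Hydrogenation of the non-conjugated C5=C6 bond (H2, PtO2, EtOAc), now with an unhindered β face, should give the Δ8-ene diester F2. Conjugate reduction of the tetrasubstituted ene-diester (Mg, MeOH) followed by NaOMe/MeOH equilibration then sets C8 and C9 under thermodynamic control and comes back to the route at 12.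

Step 18. Aqueous base may open or deprotonate the bromobutenolide, and protodeboronation or β-hydride elimination may outrun transmetalation of the alkylborane. The fallback makes C12–C13 by enolate alkylation and sets out from 23.
- Silylation of the C17 hydroxyl (TBSCl, imidazole) gives the vinyl silyl ether F3.
- Hydroboration–oxidation (9-BBN; NaOH, H2O2) gives the C12 alcohol F4.
- I2, PPh3 and imidazole give the C12 iodide F5.
- Alkylation of the lithium enolate of 3-(phenylsulfanyl)oxolan-2-one (LiN(SiMe3)2, THF/HMPA) gives the α-alkyl-α-phenylthio lactone F6.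
- Oxidation to the sulfoxide (mCPBA, −78 °C) and thermal syn-elimination into the ring (toluene, 110 °C) give the silylated butenolide F7.
- Aqueous HCl in THF removes the silyl ether and the acetonide together and comes back to the route at 27.

Step 7. Hydrogen delivery may lack facial selectivity, since the axial C11 ester on the β face competes with the methyl and silyloxy groups on the α face, and the hindered alkene may reduce slowly. The fallback sets C5 under thermodynamic control and sets out from 10. Desilylation (aq. HF, MeCN) gives the allylic alcohol F8, and MnO2 in CH2Cl2 gives the Δ5-4-ketone F9. Hydrogenation of the enone C=C (H2, Pd/C, EtOAc) gives the saturated keto diester F10 as a C5 mixture. NaOMe in MeOH then equilibrates C5 (α to the ketone) together with C9 and C8 (α to the esters) to the all-equatorial trans-fused isomer, which comes back to the route at 14.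

**Further compounds**
F1 | step 5 | dimethyl Δ5,Δ8-diene diester (10-Me α, 4-OTBS α) | C[C@@]12CCC[C@@H](O[Si](C)(C)C(C)(C)C)C1=CCC(C(=O)OC)=C2C(=O)OC
F2 | step 5 | dimethyl Δ8-ene diester, trans-fused (H5 β, 4-OTBS α) | C[C@@]12CCC[C@@H](O[Si](C)(C)C(C)(C)C)[C@H]1CCC(C(=O)OC)=C2C(=O)OC
F3 | step 18 | acetonide, C9 vinyl, C17 TBS ether | C[C@@]12CCCC3(COC(C)(C)OC3)[C@H]1CC[C@H](CO[Si](C)(C)C(C)(C)C)[C@H]2C=C
F4 | step 18 | acetonide, C12 primary alcohol, C17 TBS ether | C[C@@]12CCCC3(COC(C)(C)OC3)[C@H]1CC[C@H](CO[Si](C)(C)C(C)(C)C)[C@H]2CCO
F5 | step 18 | acetonide, C12 iodide, C17 TBS ether | C[C@@]12CCCC3(COC(C)(C)OC3)[C@H]1CC[C@H](CO[Si](C)(C)C(C)(C)C)[C@H]2CCI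
F6 | step 18 | α-alkyl-α-(phenylthio)-γ-butyrolactone (C13 epimer mixture), C17 TBS ether, acetonide | C[C@@]12CCCC3(COC(C)(C)OC3)[C@H]1CC[C@H](CO[Si](C)(C)C(C)(C)C)[C@H]2CCC4(Sc5ccccc5)CCOC4=O
F7 | step 18 | butenolide, C17 TBS ether, acetonide | C[C@@]12CCCC3(COC(C)(C)OC3)[C@H]1CC[C@H](CO[Si](C)(C)C(C)(C)C)[C@H]2CCC4=CCOC4=O
F8 | step 7 | Δ5 allylic 4α-alcohol, cis-diester | C[C@@]12CCC[C@@H](O)C1=CC[C@H](C(=O)OC)[C@@H]2C(=O)OC
F9 | step 7 | Δ5-4-ketone (enone), cis-diester | C[C@@]12CCCC(=O)C1=CC[C@H](C(=O)OC)[C@@H]2C(=O)OC
F10 | step 7 | saturated 4-keto cis-diester, C5 epimer mixture | C[C@@]12CCCC(=O)C1CC[C@H](C(=O)OC)[C@@H]2C(=O)OC
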